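**Strategy.** Longipinane numbering is used (C1 ring ketone; cyclobutane C4–C5–C11–C10; C6 gem‑dimethyl carbon). A (4+3) annulation builds the seven‑membered ring last. The key step exploits that C5 and C10 sit 1,3 on the cyclobutane: a bicyclo[3.1.1]heptan‑6‑one with cyclobutanone carbon C5 and a formyl group (C9) cis on C10 is joined in one flask with 3‑methylbut‑3‑en‑2‑one (C6–C7–C8). An enolate aldol forms C8–C9; copper hydride reduction of the tethered enone gives the C6 enolate, which closes C5–C6 on the only reachable carbonyl face. The bicycle comes from an intramolecular vinylketene [2+2] cycloaddition of an acid made by asymmetric vinylogous aldol addition.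

Key step: step 11

Remark: for the bicycles, bicycloheptane C6 = longipinane C5, C7 = C10, C4 = C1. In step 8 the vinylketene is assumed to form by deprotonation of the C3 methyl group (exocyclic alkene); the ring‑alkene isomer, if formed, would converge on 30.

Step 1
Reactants: 1 1-[(tert-butyldimethylsilyl)oxy]propan-2-one; 2 triethyl phosphonoacetate
Product: 3 ethyl (2E)-4-[(tert-butyldimethylsilyl)oxy]-3-methylbut-2-enoate
Conditions: NaH, THF, 0 °C to rt
Reagents that add atoms: none
Why: Horner–Wadsworth–Emmons olefination, in which the ester should settle trans to the larger CH2OSi group to give mainly the 2E isomer (the minor 2Z isomer is removed by chromatography).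

Step 2
Reactants: 3 ethyl (2E)-4-[(tert-butyldimethylsilyl)oxy]-3-methylbut-2-enoate
Product: 4 (2E)-4-[(tert-butyldimethylsilyl)oxy]-3-methylbut-2-en-1-ol
Conditions: iBu2AlH, CH2Cl2, −78 °C; aq. sodium potassium tartrate
Reagents that add atoms: none
Why: Ester reduction by two hydride transfers, which should leave the alkene geometry untouched.

Step 3
Reactants: 4 (2E)-4-[(tert-butyldimethylsilyl)oxy]-3-methylbut-2-en-1-ol
Product: 5 (2E)-4-[(tert-butyldimethylsilyl)oxy]-3-methylbut-2-enal
Conditions: MnO2, CH2Cl2, rt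
Reagents that add atoms: none
Why: Allylic oxidation with MnO2 should stop at the aldehyde and keep the E geometry.

Step 4
Reactants: 6 methyl 3-methylbut-2-enoate
Product: 7 tert-butyl[(1-methoxy-3-methylbuta-1,3-dien-1-yl)oxy]dimethylsilane
Conditions: LiN(iPr)2, THF, −78 °C; tert-butyldimethylsilyl chloride, DMPU
Reagents that add atoms: tert-butyldimethylsilyl chloride, CC(C)(C)[Si](C)(C)Cl
Why: γ‑Deprotonation and O‑silylation of the enoate should give the silyl dienolate needed for a vinylogous Mukaiyama aldol addition.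

Step 5
Reactants: 5 (2E)-4-[(tert-butyldimethylsilyl)oxy]-3-methylbut-2-enal; 7 tert-butyl[(1-methoxy-3-methylbuta-1,3-dien-1-yl)oxy]dimethylsilane
Product: 8 methyl (2E,5S,6E)-8-[(tert-butyldimethylsilyl)oxy]-5-hydroxy-3,7-dimethylocta-2,6-dienoate
Conditions: SiCl4, chiral 2,2′-binaphthyldiamine-derived bisphosphoramide (5 mol %, antipode that directs attack to the Si face of the aldehyde), iPr2NEt (cat.), CH2Cl2, −78 °C; aq. NaHCO3
Reagents that add atoms: none
Why: Catalytic enantioselective vinylogous Mukaiyama aldol addition (Lewis base‑activated SiCl4), in which γ‑attack should give the 2E enoate and the catalyst sets C5 as S.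

Step 6
Reactants: 8 methyl (2E,5S,6E)-8-[(tert-butyldimethylsilyl)oxy]-5-hydroxy-3,7-dimethylocta-2,6-dienoate
Product: 9 methyl (2E,5S,6E)-5,8-bis[(tert-butyldimethylsilyl)oxy]-3,7-dimethylocta-2,6-dienoate
Conditions: tert-butyldimethylsilyl triflate, 2,6-lutidine, CH2Cl2, −78 °C
Reagents that add atoms: tert-butyldimethylsilyl trifluoromethanesulfonate, CC(C)(C)[Si](C)(C)OS(=O)(=O)C(F)(F)F
Why: Silylation under non‑basic conditions protects the allylic alcohol without risk of vinylogous retro‑aldol cleavage.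

Step 7
Reactants: 9 methyl (2E,5S,6E)-5,8-bis[(tert-butyldimethylsilyl)oxy]-3,7-dimethylocta-2,6-dienoate
Product: 10 (2E,5S,6E)-5,8-bis[(tert-butyldimethylsilyl)oxy]-3,7-dimethylocta-2,6-dienoic acid
Conditions: LiOH, THF/MeOH/H2O, rt; aq. HCl to pH 4
Reagents that add atoms: lithium hydroxide, [Li+].[OH-]
Why: Saponification of the methyl ester, which both silyl ethers should survive.

Step 8
Reactants: 10 (2E,5S,6E)-5,8-bis[(tert-butyldimethylsilyl)oxy]-3,7-dimethylocta-2,6-dienoic acid
Product: 13 (4S)-4-[(tert-butyldimethylsilyl)oxy]-7-{[(tert-butyldimethylsilyl)oxy]methyl}-7-methyl-2-methylidenebicyclo[3.1.1]heptan-6-one (CH2OSi on C7 anti to the C2–C4 bridge; 4-OSi on the side of the C6 carbonyl bridge), via acid chloride 11 (not isolated), via vinylketene 12 (not isolated)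
Conditions: 1-chloro-N,N,2-trimethylprop-1-en-1-amine, CH2Cl2, 0 °C; then Et3N, toluene, 110 °C, high dilution
Reagents that add atoms: none
Why: Intramolecular vinylketene–alkene [2+2] cycloaddition, in which the ketene carbonyl carbon bonds to the less substituted alkene carbon (bridged mode) and suprafacial addition to the E alkene places the CH2OSi group anti to the three‑carbon bridge; A(1,3) strain between the allylic silyloxy group and the cis methyl turns the silyloxy group toward the carbonyl bridge, so the single C–O stereocentre fixes both bridgeheads and the quaternary carbon.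

Step 9
Reactants: 13 (4S)-4-[(tert-butyldimethylsilyl)oxy]-7-{[(tert-butyldimethylsilyl)oxy]methyl}-7-methyl-2-methylidenebicyclo[3.1.1]heptan-6-one
Product: 14 (4S)-4-[(tert-butyldimethylsilyl)oxy]-7-(hydroxymethyl)-7-methyl-2-methylidenebicyclo[3.1.1]heptan-6-one
Conditions: HF·pyridine, pyridine, THF, 0 °C
Reagents that add atoms: none
Why: Buffered fluoride desilylation should cleave the primary silyl ether faster than the hindered secondary one.

Step 10
Reactants: 14 (4S)-4-[(tert-butyldimethylsilyl)oxy]-7-(hydroxymethyl)-7-methyl-2-methylidenebicyclo[3.1.1]heptan-6-one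
Product: 15 (4S)-4-[(tert-butyldimethylsilyl)oxy]-7-methyl-2-methylidene-6-oxobicyclo[3.1.1]heptane-7-carbaldehyde (formyl group anti to the C2–C4 bridge)
Conditions: Dess–Martin periodinane, NaHCO3, CH2Cl2, rt
Reagents that add atoms: none
Why: Dess–Martin oxidation gives a non‑enolisable neopentyl aldehyde, so the quaternary centre cannot epimerise.

Step 11
Reactants: 15 (4S)-4-[(tert-butyldimethylsilyl)oxy]-7-methyl-2-methylidene-6-oxobicyclo[3.1.1]heptane-7-carbaldehyde; 16 3-methylbut-3-en-2-one
Product: 19 (1S)-1-[(tert-butyldimethylsilyl)oxy]-5,9-dihydroxylongipin-3(15)-en-7-one (5-OH syn to the C1–C3 bridge; both C9 epimers), via hydroxy enone 17 (not isolated), via copper enolate 18 (not isolated)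
Conditions: LiN(iPr)2, 16, THF, −78 °C; then 15; then [(Ph3P)CuH]6, THF/toluene, −78 to 0 °C; aq. NH4Cl
Reagents that add atoms: none
Why: The cross‑conjugated lithium enolate of 16 adds through its methylene terminus to the neopentyl aldehyde (aldol addition, C8–C9) to give 17; the copper hydride then delivers hydride to the CH2 terminus of the tethered isopropenyl ketone, which completes the gem‑dimethyl group and gives the tetrasubstituted copper enolate 18 regiospecifically, and 18 adds to the strained cyclobutanone carbonyl (C5–C6). The closest known reaction types are the kinetic lithium enolate aldol addition and the copper hydride reductive aldol cyclisation of keto enones. The seven‑membered ring closes in a 7-(enolendo)-exo-trig aldol mode across the 1,3‑cis related C9 and C5 of the cyclobutane. The new C5 stereocentre is controlled by the tether: C9 sits on the cyclobutane face anti to the C1–C3 bridge, so C6 can reach only that face of the carbonyl and the hydroxyl ends syn to the bridge, while the uncontrolled C9 carbinol centre is erased in step 12. The step needs chemoselectivity (aldehyde before the bridged ketone, 1,4‑ before 1,2‑reduction) and regioselectivity for C6 over C8 as the second nucleophile; the first is secured by the non‑enolisable, doubly shielded cyclobutanone and the conjugate‑selective hydride, the second by generating the enolate through reduction and not deprotonation.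

Step 12
Reactants: 19 (1S)-1-[(tert-butyldimethylsilyl)oxy]-5,9-dihydroxylongipin-3(15)-en-7-one
Product: 21 (1S)-1-[(tert-butyldimethylsilyl)oxy]-5-hydroxylongipina-3(15),8-dien-7-one, via mesylate 20 (not isolated)
Conditions: MeSO2Cl, Et3N, CH2Cl2, 0 °C; then DBU, rt
Reagents that add atoms: none
Why: Mesylation of the secondary C9 alcohol and E1cB elimination should give the ring (cis) enone from either C9 epimer, while the shielded tertiary C5 alcohol does not react.

Step 13
Reactants: 21 (1S)-1-[(tert-butyldimethylsilyl)oxy]-5-hydroxylongipina-3(15),8-dien-7-one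
Product: 22 (1S)-1-[(tert-butyldimethylsilyl)oxy]-7-oxolongipina-3(15),8-dien-5-yl methyl oxalate
Conditions: methyl chlorooxoacetate, DMAP, CH2Cl2, rt
Reagents that add atoms: methyl chlorooxoacetate, COC(=O)C(=O)Cl
Why: Acylation with the small, highly electrophilic oxalyl chloride half ester activates the tertiary alcohol without forming an alkoxide that could undergo retro‑aldol cleavage.

Step 14
Reactants: 22 (1S)-1-[(tert-butyldimethylsilyl)oxy]-7-oxolongipina-3(15),8-dien-5-yl methyl oxalate
Product: 23 (1S)-1-[(tert-butyldimethylsilyl)oxy]longipina-3(15),8-dien-7-one (H on C5 syn to the C1–C3 bridge)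
Conditions: Bu3SnH (0.5 M), AIBN, toluene, 110 °C
Reagents that add atoms: none
Why: Barton–McCombie‑type radical deoxygenation of a tertiary oxalate, in which the C5 cyclobutyl radical can take hydrogen only on the face left free by the seven‑membered ring, and a high stannane concentration should outrun the Dowd–Beckwith acyl shift.

Step 15
Reactants: 23 (1S)-1-[(tert-butyldimethylsilyl)oxy]longipina-3(15),8-dien-7-one
Product: 24 (1S)-1-[(tert-butyldimethylsilyl)oxy]longipina-3(15),8-dien-7-ol (7-OH on the ring face turned toward C4)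
Conditions: (S)-2-methyl-CBS-oxazaborolidine (20 mol %), catecholborane, toluene, −78 °C; aq. NaOH
Reagents that add atoms: none
Why: Corey–Bakshi–Shibata reduction under reagent control (the two ketone faces are nearly equivalent toward the locally mirror‑symmetric cage), with the quaternary C6 as the large substituent, and catecholborane chosen to avoid hydroboration of the methylidene group.

Step 16
Reactants: 25 angelic acid
Product: 26 angelic 2,4,6-trichlorobenzoic anhydride
Conditions: 2,4,6-trichlorobenzoyl chloride, Et3N, toluene, rt; filtration under argon, filtrate kept as a toluene stock solution (enough for steps 17 and 22)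
Reagents that add atoms: 2,4,6-trichlorobenzoyl chloride, O=C(Cl)c1c(Cl)cc(Cl)cc1Cl
Why: Acylation of the triethylammonium carboxylate by the aroyl chloride gives the Yamaguchi mixed anhydride, and the absence of a nucleophilic catalyst should keep the Z geometry of the angeloyl group.

Step 17
Reactants: 24 (1S)-1-[(tert-butyldimethylsilyl)oxy]longipina-3(15),8-dien-7-ol; 26 angelic 2,4,6-trichlorobenzoic anhydride
Product: 27 (1S)-1-[(tert-butyldimethylsilyl)oxy]longipina-3(15),8-dien-7-yl angelate
Conditions: Et3N, toluene, 80 °C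
Reagents that add atoms: none
Why: Yamaguchi‑type esterification without a nucleophilic catalyst, in which the alcohol attacks the angeloyl carbonyl because the aroyl carbonyl is shielded by two ortho chlorines, and the Z geometry of the angelate should be kept.

Step 18
Reactants: 27 (1S)-1-[(tert-butyldimethylsilyl)oxy]longipina-3(15),8-dien-7-yl angelate
Product: 28 (1S)-1-hydroxylongipina-3(15),8-dien-7-yl angelate
Conditions: HF·pyridine, THF, rt
Reagents that add atoms: none
Why: Fluoride desilylation under weakly acidic conditions should leave the allylic angelate in place.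

Step 19
Reactants: 28 (1S)-1-hydroxylongipina-3(15),8-dien-7-yl angelate
Product: 30 1-oxolongipina-2,8-dien-7-yl angelate, via unconjugated enone 29 (not isolated)
Conditions: Dess–Martin periodinane, NaHCO3, CH2Cl2, rt; then Et3N, rt
Reagents that add atoms: none
Why: Dess–Martin oxidation removes the relay stereocentre, and mild base moves the exocyclic alkene into conjugation to give the more stable ring enone.

Step 20
Reactants: 30 1-oxolongipina-2,8-dien-7-yl angelate
Product: 31 8,9-dihydroxy-1-oxolongipin-2-en-7-yl angelate (cis-diol on the face turned toward C11, anti to the C7 ester)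
Conditions: OsO4 (5 mol %), 4-methylmorpholine N-oxide, acetone/H2O, 0 °C
Reagents that add atoms: 4-methylmorpholine N-oxide, C[N+]1([O-])CCOCC1; water, O
Why: Catalytic osmium tetroxide syn‑dihydroxylation should occur anti to the allylic ester oxygen and prefer the isolated ring alkene over the electron‑poor enone and angelate alkenes.

Step 21
Reactants: 31 8,9-dihydroxy-1-oxolongipin-2-en-7-yl angelate
Product: 32 8-acetoxy-9-hydroxy-1-oxolongipin-2-en-7-yl angelate
Conditions: Ac2O, pyridine, CH2Cl2, −20 °C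
Reagents that add atoms: acetic anhydride, CC(=O)OC(C)=O
Why: Selective acetylation of the less hindered C8 hydroxyl, since the C9 hydroxyl is neopentylic next to the quaternary C10.

Step 22
Reactants: 32 8-acetoxy-9-hydroxy-1-oxolongipin-2-en-7-yl angelate; 26 angelic 2,4,6-trichlorobenzoic anhydride
Product: 33 8-acetoxy-7,9-bis(angeloyloxy)longipin-2-en-1-one (CNP0335415.1)
Conditions: Et3N, toluene, 80 °C
Reagents that add atoms: none
Why: Yamaguchi‑type esterification of the remaining hindered alcohol under catalyst‑free thermal conditions, which should preserve the angelate geometry and all stereocentres.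

**Compound list**

1 | 1-[(tert-butyldimethylsilyl)oxy]propan-2-one | CC(=O)CO[Si](C)(C)C(C)(C)C | starting material
2 | triethyl phosphonoacetate | CCOC(=O)CP(=O)(OCC)OCC | starting material
3 | ethyl (2E)-4-[(tert-butyldimethylsilyl)oxy]-3-methylbut-2-enoate | CCOC(=O)/C=C(\C)CO[Si](C)(C)C(C)(C)C | intermediate
4 | (2E)-4-[(tert-butyldimethylsilyl)oxy]-3-methylbut-2-en-1-ol | OC/C=C(\C)CO[Si](C)(C)C(C)(C)C | intermediate
5 | (2E)-4-[(tert-butyldimethylsilyl)oxy]-3-methylbut-2-enal | O=C/C=C(\C)CO[Si](C)(C)C(C)(C)C | intermediate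
6 | methyl 3-methylbut-2-enoate | COC(=O)C=C(C)C | starting material
7 | tert-butyl[(1-methoxy-3-methylbuta-1,3-dien-1-yl)oxy]dimethylsilane (ketene acetal isomers) | COC(O[Si](C)(C)C(C)(C)C)=CC(C)=C | intermediate
8 | methyl (2E,5S,6E)-8-[(tert-butyldimethylsilyl)oxy]-5-hydroxy-3,7-dimethylocta-2,6-dienoate | COC(=O)/C=C(\C)C[C@H](O)/C=C(\C)CO[Si](C)(C)C(C)(C)C | intermediate
9 | methyl (2E,5S,6E)-5,8-bis[(tert-butyldimethylsilyl)oxy]-3,7-dimethylocta-2,6-dienoate | COC(=O)/C=C(\C)C[C@H](O[Si](C)(C)C(C)(C)C)/C=C(\C)CO[Si](C)(C)C(C)(C)C | intermediate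
10 | (2E,5S,6E)-5,8-bis[(tert-butyldimethylsilyl)oxy]-3,7-dimethylocta-2,6-dienoic acid | OC(=O)/C=C(\C)C[C@H](O[Si](C)(C)C(C)(C)C)/C=C(\C)CO[Si](C)(C)C(C)(C)C | intermediate
11 | (2E,5S,6E)-5,8-bis[(tert-butyldimethylsilyl)oxy]-3,7-dimethylocta-2,6-dienoyl chloride | ClC(=O)/C=C(\C)C[C@H](O[Si](C)(C)C(C)(C)C)/C=C(\C)CO[Si](C)(C)C(C)(C)C | intermediate
12 | (5S,6E)-5,8-bis[(tert-butyldimethylsilyl)oxy]-7-methyl-3-methylideneocta-1,6-dien-1-one (vinylketene) | O=C=CC(=C)C[C@H](O[Si](C)(C)C(C)(C)C)/C=C(\C)CO[Si](C)(C)C(C)(C)C | intermediate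
13 | (4S)-4-[(tert-butyldimethylsilyl)oxy]-7-{[(tert-butyldimethylsilyl)oxy]methyl}-7-methyl-2-methylidenebicyclo[3.1.1]heptan-6-one | O=C1[C@@H]2C(=C)C[C@H](O[Si](C)(C)C(C)(C)C)[C@H]1[C@]2(C)CO[Si](C)(C)C(C)(C)C | intermediate
14 | (4S)-4-[(tert-butyldimethylsilyl)oxy]-7-(hydroxymethyl)-7-methyl-2-methylidenebicyclo[3.1.1]heptan-6-one | O=C1[C@@H]2C(=C)C[C@H](O[Si](C)(C)C(C)(C)C)[C@H]1[C@]2(C)CO | intermediate
15 | (4S)-4-[(tert-butyldimethylsilyl)oxy]-7-methyl-2-methylidene-6-oxobicyclo[3.1.1]heptane-7-carbaldehyde | O=C1[C@@H]2C(=C)C[C@H](O[Si](C)(C)C(C)(C)C)[C@H]1[C@]2(C)C=O | intermediate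
16 | 3-methylbut-3-en-2-one | CC(=O)C(C)=C | starting material
17 | (4S)-4-[(tert-butyldimethylsilyl)oxy]-7-(1-hydroxy-4-methyl-3-oxopent-4-en-1-yl)-7-methyl-2-methylidenebicyclo[3.1.1]heptan-6-one (both carbinol epimers) | C=C(C)C(=O)CC(O)[C@@]1(C)[C@@H]2[C@@H](O[Si](C)(C)C(C)(C)C)CC(=C)[C@H]1C2=O | intermediate
18 | copper enolate of the reduced side-chain ketone of 17 (C6=C7 enolate, written as the enol) | CC(C)=C(O)CC(O)[C@@]1(C)[C@@H]2[C@@H](O[Si](C)(C)C(C)(C)C)CC(=C)[C@H]1C2=O | intermediate
19 | (1S)-1-[(tert-butyldimethylsilyl)oxy]-5,9-dihydroxylongipin-3(15)-en-7-one (5-OH syn to the C1–C3 bridge; C9 epimers) | O=C1CC(O)[C@@]2(C)[C@@H]3[C@@H](O[Si](C)(C)C(C)(C)C)CC(=C)[C@H]2[C@]3(O)C1(C)C | intermediate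
20 | 9-O-methanesulfonate of 19 | O=C1CC(OS(C)(=O)=O)[C@@]2(C)[C@@H]3[C@@H](O[Si](C)(C)C(C)(C)C)CC(=C)[C@H]2[C@]3(O)C1(C)C | intermediate
21 | (1S)-1-[(tert-butyldimethylsilyl)oxy]-5-hydroxylongipina-3(15),8-dien-7-one | O=C1C=C[C@@]2(C)[C@@H]3[C@@H](O[Si](C)(C)C(C)(C)C)CC(=C)[C@H]2[C@]3(O)C1(C)C | intermediate
22 | (1S)-1-[(tert-butyldimethylsilyl)oxy]-7-oxolongipina-3(15),8-dien-5-yl methyl oxalate | O=C1C=C[C@@]2(C)[C@@H]3[C@@H](O[Si](C)(C)C(C)(C)C)CC(=C)[C@H]2[C@]3(OC(=O)C(=O)OC)C1(C)C | intermediate
23 | (1S)-1-[(tert-butyldimethylsilyl)oxy]longipina-3(15),8-dien-7-one | O=C1C=C[C@@]2(C)[C@@H]3[C@@H](O[Si](C)(C)C(C)(C)C)CC(=C)[C@H]2[C@@H]3C1(C)C | intermediate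
24 | (1S)-1-[(tert-butyldimethylsilyl)oxy]longipina-3(15),8-dien-7-ol (7-OH toward C4) | O[C@@H]1C=C[C@@]2(C)[C@@H]3[C@@H](O[Si](C)(C)C(C)(C)C)CC(=C)[C@H]2[C@@H]3C1(C)C | intermediate
25 | angelic acid, (2Z)-2-methylbut-2-enoic acid | C/C=C(/C)C(=O)O | starting material
26 | angelic 2,4,6-trichlorobenzoic anhydride | C/C=C(/C)C(=O)OC(=O)c1c(Cl)cc(Cl)cc1Cl | intermediate
27 | (1S)-1-[(tert-butyldimethylsilyl)oxy]longipina-3(15),8-dien-7-yl angelate | C/C=C(/C)C(=O)O[C@@H]1C=C[C@@]2(C)[C@@H]3[C@@H](O[Si](C)(C)C(C)(C)C)CC(=C)[C@H]2[C@@H]3C1(C)C | intermediate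
28 | (1S)-1-hydroxylongipina-3(15),8-dien-7-yl angelate | C/C=C(/C)C(=O)O[C@@H]1C=C[C@@]2(C)[C@@H]3[C@@H](O)CC(=C)[C@H]2[C@@H]3C1(C)C | intermediate
29 | 1-oxolongipina-3(15),8-dien-7-yl angelate | C/C=C(/C)C(=O)O[C@@H]1C=C[C@@]2(C)[C@@H]3C(=O)CC(=C)[C@H]2[C@@H]3C1(C)C | intermediate
30 | 1-oxolongipina-2,8-dien-7-yl angelate | C/C=C(/C)C(=O)O[C@@H]1C=C[C@@]2(C)[C@@H]3C(=O)C=C(C)[C@H]2[C@@H]3C1(C)C | intermediate
31 | 8,9-dihydroxy-1-oxolongipin-2-en-7-yl angelate (8,9-cis-diol anti to the 7-ester) | C/C=C(/C)C(=O)O[C@@H]1[C@@H](O)[C@@H](O)[C@@]2(C)[C@@H]3C(=O)C=C(C)[C@H]2[C@@H]3C1(C)C | intermediate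
32 | 8-acetoxy-9-hydroxy-1-oxolongipin-2-en-7-yl angelate | C/C=C(/C)C(=O)O[C@@H]1[C@@H](OC(C)=O)[C@@H](O)[C@@]2(C)[C@@H]3C(=O)C=C(C)[C@H]2[C@@H]3C1(C)C | intermediate
33 | 8-acetoxy-7,9-bis(angeloyloxy)longipin-2-en-1-one (CNP0335415.1) | C/C=C(/C)C(=O)O[C@@H]1[C@@H](OC(C)=O)[C@@H](OC(=O)/C(C)=C\C)[C@@]2(C)[C@@H]3C(=O)C=C(C)[C@H]2[C@@H]3C1(C)C | target

**Step count.** Total: 22 steps. Longest linear sequence: 20 steps (steps 1–3, 5–15 and 17–22, from 1); steps 4 and 16 are side branches.

**Steps most likely to fail**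

Step 11. The ketone–ketone aldol closure onto the hindered cyclobutanone may reverse (retro‑aldol of the copper aldolate). The C9 alkoxide may add reversibly to the cyclobutanone and mask it, or the lithium aldolate may fragment before the reduction, so that the second bond does not persist. Fallback, setting out from 15 and coming back at 19: the aldol is run on its own (lithium enolate of 16, −78 °C, acidic quench) and hydroxy enone 17 is isolated. Silylation (Et3SiCl, imidazole) gives the triethylsilyl ether of 17 F1. Rhodium‑catalysed 1,4‑hydrosilylation (Et3SiH, RhCl(PPh3)3) converts the enone into the tetrasubstituted triethylsilyl enol ether F2. TiCl4 (CH2Cl2, −78 °C) then closes the seven‑membered ring by an intramolecular Mukaiyama aldol addition, which is driven forward by silyl transfer and chelation, and gives the 9‑O‑triethylsilyl ether of 19 F3. Dilute aqueous HCl in THF at 0 °C cleaves the triethylsilyl ether and returns 19.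

Step 14 (with its preparation in step 13). The β‑keto cyclobutyl radical may undergo 1,2‑acyl migration onto the neighbouring carbonyl (ring contraction), tin radicals may reduce the enone, and acylation of the shielded tertiary alcohol may be sluggish. Fallback, setting out from 21 and coming back at 24: the ketone is reduced first under the conditions of step 15 to the allylic diol F4. The secondary hydroxyl is silylated (Et3SiCl, imidazole) to the 7‑triethylsilyl ether F5. The tertiary alcohol is converted into the methyl oxalate F6 and reduced (Bu3SnH, AIBN) to the deoxygenated silyl ether F7, where no carbonyl is left next to the radical. Pyridinium p‑toluenesulfonate in methanol removes the triethylsilyl group and gives 24.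

Step 22. Under the forcing acylation the acetyl group may migrate from O8 to the free cis O9, and the angelate may partly isomerise from Z to E. Fallback, setting out from 31 and coming back at 33: the less hindered C8 hydroxyl is masked as the 8‑triethylsilyl ether F8 (Et3SiCl, imidazole, −20 °C). The C9 hydroxyl is angeloylated with 26 to give the silylated bis‑angelate F9. HF·pyridine frees the C8 alcohol F10, and acetylation (Ac2O, pyridine) as the last operation gives 33.

Further compounds
F1 | step 11 | triethylsilyl ether of 17 | C=C(C)C(=O)CC(O[Si](CC)(CC)CC)[C@@]1(C)[C@@H]2[C@@H](O[Si](C)(C)C(C)(C)C)CC(=C)[C@H]1C2=O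
F2 | step 11 | tetrasubstituted triethylsilyl enol ether of the reduced ketone (bis-triethylsilyl compound) | CC(C)=C(O[Si](CC)(CC)CC)CC(O[Si](CC)(CC)CC)[C@@]1(C)[C@@H]2[C@@H](O[Si](C)(C)C(C)(C)C)CC(=C)[C@H]1C2=O
F3 | step 11 | 9-O-triethylsilyl ether of 19 | O=C1CC(O[Si](CC)(CC)CC)[C@@]2(C)[C@@H]3[C@@H](O[Si](C)(C)C(C)(C)C)CC(=C)[C@H]2[C@]3(O)C1(C)C
F4 | step 14 | (1S)-1-[(tert-butyldimethylsilyl)oxy]longipina-3(15),8-diene-5,7-diol | O[C@@H]1C=C[C@@]2(C)[C@@H]3[C@@H](O[Si](C)(C)C(C)(C)C)CC(=C)[C@H]2[C@]3(O)C1(C)C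
F5 | step 14 | (1S)-1-[(tert-butyldimethylsilyl)oxy]-7-[(triethylsilyl)oxy]longipina-3(15),8-dien-5-ol | CC[Si](CC)(CC)O[C@@H]1C=C[C@@]2(C)[C@@H]3[C@@H](O[Si](C)(C)C(C)(C)C)CC(=C)[C@H]2[C@]3(O)C1(C)C
F6 | step 14 | (1S)-1-[(tert-butyldimethylsilyl)oxy]-7-[(triethylsilyl)oxy]longipina-3(15),8-dien-5-yl methyl oxalate | CC[Si](CC)(CC)O[C@@H]1C=C[C@@]2(C)[C@@H]3[C@@H](O[Si](C)(C)C(C)(C)C)CC(=C)[C@H]2[C@]3(OC(=O)C(=O)OC)C1(C)C
F7 | step 14 | (1S)-1-[(tert-butyldimethylsilyl)oxy]-7-[(triethylsilyl)oxy]longipina-3(15),8-diene | CC[Si](CC)(CC)O[C@@H]1C=C[C@@]2(C)[C@@H]3[C@@H](O[Si](C)(C)C(C)(C)C)CC(=C)[C@H]2[C@@H]3C1(C)C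
F8 | step 22 | 9-hydroxy-1-oxo-8-[(triethylsilyl)oxy]longipin-2-en-7-yl angelate | C/C=C(/C)C(=O)O[C@@H]1[C@@H](O[Si](CC)(CC)CC)[C@@H](O)[C@@]2(C)[C@@H]3C(=O)C=C(C)[C@H]2[C@@H]3C1(C)C
F9 | step 22 | 7,9-bis(angeloyloxy)-8-[(triethylsilyl)oxy]longipin-2-en-1-one | C/C=C(/C)C(=O)O[C@@H]1[C@@H](O[Si](CC)(CC)CC)[C@@H](OC(=O)/C(C)=C\C)[C@@]2(C)[C@@H]3C(=O)C=C(C)[C@H]2[C@@H]3C1(C)C
F10 | step 22 | 7,9-bis(angeloyloxy)-8-hydroxylongipin-2-en-1-one | C/C=C(/C)C(=O)O[C@@H]1[C@@H](O)[C@@H](OC(=O)/C(C)=C\C)[C@@]2(C)[C@@H]3C(=O)C=C(C)[C@H]2[C@@H]3C1(C)C
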